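The only stereocentre, C3 of the pyran ring (ring C), is traced back to a flat isoflavone whose C4 carbonyl acts as a temporary relay. One transfer hydrogenation with RuCl[(R,R)-TsDPEN](p-cymene) saturates C2=C3 and then reduces the C4 ketone under dynamic kinetic resolution. Because C3 is a benzylic methine next to C4, it epimerises at the ketone stage and is funnelled into the cis-(3R,4R) alcohol; the C4 oxygen is then removed by ionic deoxygenation. The precursor is the achiral 5,2'-dimethoxy-7,4'-bis(MOM-oxy)-6-prenylisoflavone, made by Suzuki coupling of a 3-iodochromone (prenyl placed by para-Claisen-Cope rearrangement) with a ring B boronic acid.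

Key step: step 8

Assumption: the sense of induction follows the aryl ketone model ((R,R) ligand giving the 4R carbinol); if the opposite sense were found, the (S,S) complex would be used with no other change.

Step 1
Reactants: 1 2',4'-dihydroxy-6'-methoxyacetophenone
Product: 2 2'-hydroxy-6'-methoxy-4'-(methoxymethoxy)acetophenone
Conditions: MOMCl (1.1 equiv), K2CO3, acetone, 0 °C to rt
Reagents that add atoms: chloromethyl methyl ether (MOMCl), COCCl
Why: Williamson-type O-alkylation with MOMCl, in which the 2'-OH is tied up in a hydrogen bond to the acetyl carbonyl, so one equivalent of the electrophile should cap only the free, more acidic 4'-OH.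

Step 2
Reactants: 2 2'-hydroxy-6'-methoxy-4'-(methoxymethoxy)acetophenone; 3 prenyl bromide (1-bromo-3-methylbut-2-ene)
Product: 4 6'-methoxy-4'-(methoxymethoxy)-2'-(3-methylbut-2-enyloxy)acetophenone
Conditions: K2CO3, DMF, 60 °C
Reagents that add atoms: none
Why: Williamson ether synthesis, in which the carbonate in hot DMF breaks the chelate and the 2'-phenoxide attacks the primary allylic bromide by SN2 at oxygen, the MOM acetal being inert to base.

Step 3
Reactants: 4 6'-methoxy-4'-(methoxymethoxy)-2'-(3-methylbut-2-enyloxy)acetophenone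
Product: 7 2'-hydroxy-6'-methoxy-4'-(methoxymethoxy)-5'-(3-methylbut-2-enyl)acetophenone, via ortho-dienone 5 (not isolated), via para-dienone 6 (not isolated)
Conditions: N,N-diethylaniline, 200 °C, argon, sealed tube
Reagents that add atoms: none
Why: Para-Claisen-Cope rearrangement, in which a [3,3] shift to C3' gives ortho-dienone 5, whose congested 1,1-dimethylallyl group moves on by a Cope [3,3] shift to C5' (para-dienone 6) before enolisation can fix it, and tautomerisation then gives the chelated phenol that becomes O1, with a normal prenyl group between OMe and OMOM.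

Step 4
Reactants: 7 2'-hydroxy-6'-methoxy-4'-(methoxymethoxy)-5'-(3-methylbut-2-enyl)acetophenone
Product: 9 3-iodo-5-methoxy-7-(methoxymethoxy)-6-(3-methylbut-2-enyl)-4H-chromen-4-one, via enaminone 8 (not isolated)
Conditions: DMF dimethyl acetal, 90 °C; evaporate; I2 (1.05 equiv), pyridine, CHCl3, 0 °C to rt; aq Na2S2O3
Reagents that add atoms: N,N-dimethylformamide dimethyl acetal, COC(OC)N(C)C; iodine, II
Why: Condensation of the methyl ketone with the amide acetal gives enaminone 8, and iodine-induced cyclisation (iodination of the enamine carbon, attack of the chelated phenol on the iminium carbon to form the O1-C2 bond, loss of dimethylamine) closes ring C; the enaminone is far more nucleophilic than the prenyl alkene, which has no free OH beside it, so one equivalent of iodine buffered by pyridine should spare it.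

Step 5
Reactants: 10 4-bromo-3-methoxyphenol
Product: 11 1-bromo-2-methoxy-4-(methoxymethoxy)benzene
Conditions: MOMCl, K2CO3, acetone, rt to 50 °C
Reagents that add atoms: chloromethyl methyl ether (MOMCl), COCCl
Why: Williamson-type O-alkylation of the phenoxide with MOMCl, the aryl bromide being inert.

Step 6
Reactants: 11 1-bromo-2-methoxy-4-(methoxymethoxy)benzene
Product: 13 [2-methoxy-4-(methoxymethoxy)phenyl]boronic acid, via aryllithium 12 (not isolated)
Conditions: n-BuLi, THF, −78 °C; B(OiPr)3, −78 °C to rt; H2O, 1 M HCl to pH 6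
Reagents that add atoms: triisopropyl borate, CC(C)OB(OC(C)C)OC(C)C; water, O
Why: Lithiation-borylation, in which bromine-lithium exchange at −78 °C outruns ortho-lithiation next to the OMe and OMOM groups, the aryllithium adds to the borate, and hydrolysis at pH 6 frees the boronic acid without touching the MOM acetal.

Step 7
Reactants: 9 3-iodo-5-methoxy-7-(methoxymethoxy)-6-(3-methylbut-2-enyl)-4H-chromen-4-one; 13 [2-methoxy-4-(methoxymethoxy)phenyl]boronic acid
Product: 14 5-methoxy-3-[2-methoxy-4-(methoxymethoxy)phenyl]-7-(methoxymethoxy)-6-(3-methylbut-2-enyl)-4H-chromen-4-one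
Conditions: Pd(dppf)Cl2 (5 mol %), Na2CO3, DME/H2O, 80 °C
Reagents that add atoms: none
Why: Suzuki-Miyaura coupling, in which the zerovalent palladium species generated from Pd(dppf)Cl2 inserts into the C3-I bond of the chromone, the boronate transmetalates and reductive elimination forms the C3-C1' bond, with the prenyl alkene and the acetals as spectators.

Step 8
Reactants: 14 5-methoxy-3-[2-methoxy-4-(methoxymethoxy)phenyl]-7-(methoxymethoxy)-6-(3-methylbut-2-enyl)-4H-chromen-4-one
Product: 16 (3R,4R)-cis-5-methoxy-3-[2-methoxy-4-(methoxymethoxy)phenyl]-7-(methoxymethoxy)-6-(3-methylbut-2-enyl)chroman-4-ol, via racemic isoflavanone 15 (not isolated)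
Conditions: RuCl[(R,R)-TsDPEN](p-cymene) (5 mol %), HCO2H/Et3N (1:1), EtOAc, 40 °C, argon
Reagents that add atoms: none
Why: The 16-electron amido complex formed from RuCl[(R,R)-TsDPEN](p-cymene) by loss of HCl dehydrogenates formate to RuH[(R,R)-TsDPEN](p-cymene), which delivers hydride to C2 of the chromone enone (proton to C3) to give racemic isoflavanone 15 and then reduces its C4 ketone through the outer-sphere, six-membered N-H/Ru-H transition state; the closest known reaction type is the asymmetric transfer hydrogenation of isoflavones and racemic isoflavanones to cis-isoflavan-4-ols with dynamic kinetic resolution (Noyori-Ikariya type). No ring is closed: the step only forms the C2-H, C3-H and C4-H bonds on the existing pyran ring. The C4 centre is set by the catalyst, the CH/pi contact between the cymene ligand and ring A being expected to expose the carbonyl face that leads to the 4R carbinol with the (R,R) ligand, as for simple aryl ketones. The C3 centre is set by dynamic kinetic resolution: hydride enters anti to the 3-aryl group, so only the 3R ketone presents the catalyst-preferred face unhindered and is reduced quickly, while the 3S ketone epimerises through its enol in the amine-formate medium and drains into the same cis-(3R,4R) alcohol. The step needs chemoselectivity (enone and ketone over the prenyl alkene, which an outer-sphere hydride does not touch, with aryl ethers and MOM acetals inert) together with enantioface selection at C4 and cis diastereoselection, and the substrate secures the latter two through its fused ring A next to the carbonyl and the acidic benzylic, alpha-keto C3-H that makes epimerisation faster than reduction of the slow enantiomer.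

Step 9
Reactants: 16 (3R,4R)-cis-5-methoxy-3-[2-methoxy-4-(methoxymethoxy)phenyl]-7-(methoxymethoxy)-6-(3-methylbut-2-enyl)chroman-4-ol
Product: 17 (3R)-5-methoxy-3-[2-methoxy-4-(methoxymethoxy)phenyl]-7-(methoxymethoxy)-6-(3-methylbut-2-enyl)chroman
Conditions: Et3SiH (5 equiv), then BF3·OEt2 (0.5 equiv), CH2Cl2, −78 °C; Et3N, then aq NaHCO3
Reagents that add atoms: none
Why: Ionic hydrogenation, in which BF3 ionises the C4-OH to a benzylic cation stabilised by O1, the 5-OMe and the 7-OMOM oxygen, and the silane, present in excess before the acid is added, should trap it at −78 °C faster than it can lose the C3 proton, so C3 stays R, while the isolated prenyl alkene (which hydrogenolysis over palladium would saturate) and the acetals should survive the cold aprotic conditions.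

Step 10
Reactants: 17 (3R)-5-methoxy-3-[2-methoxy-4-(methoxymethoxy)phenyl]-7-(methoxymethoxy)-6-(3-methylbut-2-enyl)chroman
Product: 18 (3R)-3-(4-hydroxy-2-methoxyphenyl)-5-methoxy-6-(3-methylbut-2-enyl)chroman-7-ol
Conditions: 3 M aq HCl/MeOH (1:10), rt; aq NaHCO3
Reagents that add atoms: none
Why: Acid-catalysed methanolysis of the two MOM acetals (transacetalisation to dimethoxymethane) is much faster at room temperature than Markovnikov protonation of the prenyl alkene, so both phenols should be freed without closure of the 7-OH onto the side chain and without any effect on C3.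

Compound list
1 | 1-(2,4-dihydroxy-6-methoxyphenyl)ethanone (2',4'-dihydroxy-6'-methoxyacetophenone) | CC(=O)c1c(O)cc(O)cc1OC | starting material
2 | 1-[2-hydroxy-6-methoxy-4-(methoxymethoxy)phenyl]ethanone | CC(=O)c1c(O)cc(OCOC)cc1OC | intermediate
3 | prenyl bromide (1-bromo-3-methylbut-2-ene) | CC(C)=CCBr | starting material
4 | 1-[2-methoxy-4-(methoxymethoxy)-6-(3-methylbut-2-enyloxy)phenyl]ethanone | CC(=O)c1c(OCC=C(C)C)cc(OCOC)cc1OC | intermediate
5 | ortho-dienone, racemic 2-acetyl-3-methoxy-5-(methoxymethoxy)-6-(2-methylbut-3-en-2-yl)cyclohexa-2,4-dien-1-one | CC(=O)C1=C(OC)C=C(OCOC)C(C(C)(C)C=C)C1=O | intermediate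
6 | para-dienone, racemic 2-acetyl-3-methoxy-5-(methoxymethoxy)-4-(3-methylbut-2-enyl)cyclohexa-2,5-dien-1-one | CC(=O)C1=C(OC)C(CC=C(C)C)C(OCOC)=CC1=O | intermediate
7 | 1-[6-hydroxy-2-methoxy-4-(methoxymethoxy)-3-(3-methylbut-2-enyl)phenyl]ethanone | CC(=O)c1c(O)cc(OCOC)c(CC=C(C)C)c1OC | intermediate
8 | (E)-3-(dimethylamino)-1-[6-hydroxy-2-methoxy-4-(methoxymethoxy)-3-(3-methylbut-2-enyl)phenyl]prop-2-en-1-one | CN(C)/C=C/C(=O)c1c(O)cc(OCOC)c(CC=C(C)C)c1OC | intermediate
9 | 3-iodo-5-methoxy-7-(methoxymethoxy)-6-(3-methylbut-2-enyl)-4H-chromen-4-one | O=c1c(I)coc2cc(OCOC)c(CC=C(C)C)c(OC)c12 | intermediate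
10 | 4-bromo-3-methoxyphenol | COc1cc(O)ccc1Br | starting material
11 | 1-bromo-2-methoxy-4-(methoxymethoxy)benzene | COCOc1ccc(Br)c(OC)c1 | intermediate
12 | [2-methoxy-4-(methoxymethoxy)phenyl]lithium | [Li]c1ccc(OCOC)cc1OC | intermediate
13 | [2-methoxy-4-(methoxymethoxy)phenyl]boronic acid | COCOc1ccc(B(O)O)c(OC)c1 | intermediate
14 | 5-methoxy-3-[2-methoxy-4-(methoxymethoxy)phenyl]-7-(methoxymethoxy)-6-(3-methylbut-2-enyl)-4H-chromen-4-one | COCOc1ccc(-c2coc3cc(OCOC)c(CC=C(C)C)c(OC)c3c2=O)c(OC)c1 | intermediate
15 | racemic 5-methoxy-3-[2-methoxy-4-(methoxymethoxy)phenyl]-7-(methoxymethoxy)-6-(3-methylbut-2-enyl)chroman-4-one | COCOc1ccc(C2COc3cc(OCOC)c(CC=C(C)C)c(OC)c3C2=O)c(OC)c1 | intermediate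
16 | (3R,4R)-5-methoxy-3-[2-methoxy-4-(methoxymethoxy)phenyl]-7-(methoxymethoxy)-6-(3-methylbut-2-enyl)chroman-4-ol (3-aryl and 4-OH cis) | COc1cc(OCOC)ccc1[C@@H]1COc2cc(OCOC)c(CC=C(C)C)c(OC)c2[C@@H]1O | intermediate
17 | (3R)-5-methoxy-3-[2-methoxy-4-(methoxymethoxy)phenyl]-7-(methoxymethoxy)-6-(3-methylbut-2-enyl)chroman | COc1cc(OCOC)ccc1[C@@H]1COc2cc(OCOC)c(CC=C(C)C)c(OC)c2C1 | intermediate
18 | (3R)-3-(4-hydroxy-2-methoxyphenyl)-5-methoxy-6-(3-methylbut-2-enyl)chroman-7-ol | COc1cc(O)ccc1[C@@H]1COc2cc(O)c(CC=C(C)C)c(OC)c2C1 | target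

Total step count: 10. Longest linear sequence: 8 steps (steps 1 to 4 and 7 to 10, from 1); the ring B branch takes 2 steps (5 and 6).

Steps most likely to fail

Step 8. Hydride transfer to the electron-rich C4 carbonyl, which is flanked by the 5-OMe group and the 3-aryl group, may be too slow, so that the cascade stalls at the isoflavanone stage or the reduction loses its enantio- and diastereocontrol. The fallback sets out from 14 and comes back at 17, giving up catalytic control in favour of resolution. Conjugate reduction of 14 with LiBH(s-Bu)3 in THF at −78 °C should give racemic isoflavanone 15 in isolated form. NaBH4 in MeOH/THF at 0 °C should then give the racemic isoflavan-4-ol mixture F1, whose cis/trans composition is irrelevant because C4 is erased. Et3SiH/BF3·OEt2 under the conditions of step 9 should give the racemic isoflavan F2. Preparative HPLC on a cellulose tris(3,5-dimethylphenylcarbamate) stationary phase should separate the enantiomers, and the 3R isomer is 17.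

Step 9. The C4 cation may lose the C3 proton to give the isoflav-3-ene, whose re-protonation and reduction would erode the configuration at C3, and the Lewis acid may cleave or reduce the MOM acetals. The fallback sets out from 16 and comes back at 17 by a Barton-McCombie deoxygenation. NaH, CS2 and then MeI in THF at 0 °C should give the S-methyl xanthate F3, and Bu3SnH with AIBN in toluene at 80 °C should give 17. C4 then passes through a radical, never a cation, so the C3-H bond is not engaged. In the cis alcohol the C3-H lies anti to the xanthate, so a Chugaev syn-elimination is not available.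

Step 10. Acid may protonate the prenyl alkene, with closure of the freed 7-OH to a 2,2-dimethylchroman, and the methoxymethyl cation released may alkylate the very electron-rich ring A at C8. The fallback sets out from 14 and comes back at 18 by changing the protecting groups at the isoflavone stage, where ring A is deactivated by the C4 carbonyl. Methanolic HCl on 14 should give the diphenol isoflavone F4, and TIPSCl with imidazole in DMF the bis(triisopropylsilyl) ether F5. The conditions of step 8 should then give, through the silylated isoflavanone F6 formed in the flask, the silylated cis-(3R,4R) alcohol F7, and the conditions of step 9 the silylated (3R)-isoflavan F8. Bu4NF buffered with AcOH in THF at 0 °C should then free both phenols and give 18 without any acid.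

Further compounds
F1 | step 8 | racemic 5-methoxy-3-[2-methoxy-4-(methoxymethoxy)phenyl]-7-(methoxymethoxy)-6-(3-methylbut-2-enyl)chroman-4-ol (cis/trans mixture) | COc1cc(OCOC)ccc1C1COc2cc(OCOC)c(CC=C(C)C)c(OC)c2C1O
F2 | step 8 | racemic 5-methoxy-3-[2-methoxy-4-(methoxymethoxy)phenyl]-7-(methoxymethoxy)-6-(3-methylbut-2-enyl)chroman | COc1cc(OCOC)ccc1C1COc2cc(OCOC)c(CC=C(C)C)c(OC)c2C1
F3 | step 9 | O-[(3R,4R)-5-methoxy-3-[2-methoxy-4-(methoxymethoxy)phenyl]-7-(methoxymethoxy)-6-(3-methylbut-2-enyl)chroman-4-yl] S-methyl dithiocarbonate | COc1cc(OCOC)ccc1[C@@H]1COc2cc(OCOC)c(CC=C(C)C)c(OC)c2[C@@H]1OC(=S)SC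
F4 | step 10 | 7-hydroxy-3-(4-hydroxy-2-methoxyphenyl)-5-methoxy-6-(3-methylbut-2-enyl)-4H-chromen-4-one | COc1cc(O)ccc1-c1coc2cc(O)c(CC=C(C)C)c(OC)c2c1=O
F5 | step 10 | 5-methoxy-3-[2-methoxy-4-(triisopropylsilyloxy)phenyl]-6-(3-methylbut-2-enyl)-7-(triisopropylsilyloxy)-4H-chromen-4-one | COc1cc(O[Si](C(C)C)(C(C)C)C(C)C)ccc1-c1coc2cc(O[Si](C(C)C)(C(C)C)C(C)C)c(CC=C(C)C)c(OC)c2c1=O
F6 | step 10 | racemic 5-methoxy-3-[2-methoxy-4-(triisopropylsilyloxy)phenyl]-6-(3-methylbut-2-enyl)-7-(triisopropylsilyloxy)chroman-4-one | COc1cc(O[Si](C(C)C)(C(C)C)C(C)C)ccc1C1COc2cc(O[Si](C(C)C)(C(C)C)C(C)C)c(CC=C(C)C)c(OC)c2C1=O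
F7 | step 10 | (3R,4R)-cis-5-methoxy-3-[2-methoxy-4-(triisopropylsilyloxy)phenyl]-6-(3-methylbut-2-enyl)-7-(triisopropylsilyloxy)chroman-4-ol | COc1cc(O[Si](C(C)C)(C(C)C)C(C)C)ccc1[C@@H]1COc2cc(O[Si](C(C)C)(C(C)C)C(C)C)c(CC=C(C)C)c(OC)c2[C@@H]1O
F8 | step 10 | (3R)-5-methoxy-3-[2-methoxy-4-(triisopropylsilyloxy)phenyl]-6-(3-methylbut-2-enyl)-7-(triisopropylsilyloxy)chroman | COc1cc(O[Si](C(C)C)(C(C)C)C(C)C)ccc1[C@@H]1COc2cc(O[Si](C(C)C)(C(C)C)C(C)C)c(CC=C(C)C)c(OC)c2C1
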